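**Assumptions.** The target has no stereocenters, so nothing needs to be set or protected against scrambling. The aryl sulfate monoester is made and isolated as its salt (tributylammonium, then sodium) because the free acid is hydrolytically labile. The SMILES below show the drawn free acid.

## Retrosynthetic overview
1. The target comes from hydrogenolysis of the two B-ring benzyl ethers of the 7-O-sulfate. The sulfate is installed by regioselective sulfation of the most acidic 7-OH of a 5,6,7-trihydroxyflavone.
2. The pyranone ring is built in one Pd step, not by Baker–Venkataraman or chalcone cyclization. A carbonylative Sonogashira coupling of an A-ring o-iodophenol with a B-ring terminal alkyne and CO forms the C4a–C4 bond, and a 6-endo oxa-Michael closure forms O1–C2.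
3. The A-ring iodophenol comes from NIS iodination of 3,4,5-tris(MOM-oxy)phenol, which comes from Dakin-type oxidation of tris-MOM gallaldehyde.
4. The B-ring alkyne comes from Ohira–Bestmann homologation of 3,4-bis(benzyloxy)benzaldehyde.
5. Ring order: the A and B benzene rings are pre-existing, and the C ring is formed last, in the annulation.

## Route

**Step 1**
Reactants: 1 (3,4,5-trihydroxybenzaldehyde)
Product: 2 (3,4,5-tris(methoxymethoxy)benzaldehyde)
Conditions: MOMCl, iPr2NEt, CH2Cl2/DMF, 0 °C → rt
Reagents that add atoms: MOMCl, ClCOC
Why: Williamson-type O-alkylation of the three phenols as MOM acetals, which survive Pd/CO/amine conditions and are later removed by acid without touching benzyl ethers.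

**Step 2**
Reactants: 2
Product: 3 (3,4,5-tris(methoxymethoxy)phenol)
Conditions: mCPBA, NaHCO3, CH2Cl2, 0 °C → rt; then K2CO3, MeOH, rt (one pot, aryl formate not isolated)
Reagents that add atoms: mCPBA, OOC(=O)c1cccc(Cl)c1 (supplies the phenol oxygen)
Why: Dakin-type Baeyer–Villiger oxidation of an electron-rich aryl aldehyde, with aryl migration to give the formate, which methanolysis cleaves to the phenol.

**Step 3**
Reactants: 3
Product: 4 (2-iodo-3,4,5-tris(methoxymethoxy)phenol)
Conditions: NIS (1.05 equiv), MeCN, 0 °C → rt, dark
Reagents that add atoms: NIS, O=C1CCC(=O)N1I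
Why: Electrophilic aromatic iodination ortho to the OH. The only ring C–H positions (C2 and C6) are equivalent, so regiochemistry is unambiguous, and the buffer-free, acid-free conditions spare the MOM groups.

**Step 4**
Reactants: 5 (3,4-bis(benzyloxy)benzaldehyde)
Product: 6 (1,2-bis(benzyloxy)-4-ethynylbenzene)
Conditions: Bestmann–Ohira reagent, K2CO3, MeOH, 0 °C → rt
Reagents that add atoms: dimethyl (1-diazo-2-oxopropyl)phosphonate, COP(=O)(OC)C(=[N+]=[N-])C(C)=O (supplies the terminal alkyne carbon)
Why: Seyferth–Gilbert homologation via a vinylidene carbene and 1,2-aryl shift, under conditions mild enough to leave the benzyl ethers intact.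

**Step 5 (key step)**
Reactants: 4 (iodophenol) + 6 (alkyne)
Product: 7 (3',4'-bis(benzyloxy)-5,6,7-tris(methoxymethoxy)flavone)
Conditions: PdCl2(PPh3)2 (5 mol %), PPh3 (10 mol %), CO (1 atm, balloon), Et3N, DMF, 80 °C
Reagents that add atoms: carbon monoxide, [C-]#[O+] (becomes the C4 carbonyl)
Why: Pd-catalysed carbonylative Sonogashira coupling gives the o-hydroxyaryl ynone, which undergoes base-mediated 6-endo oxa-Michael cyclization to the flavone. The single phenol defines the A-ring regiochemistry, with O1 on C8a and the 5-OMOM ortho to the new carbonyl.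

**Step 6**
Reactants: 7
Product: 8 (3',4'-bis(benzyloxy)-5,6,7-trihydroxyflavone)
Conditions: 3 M HCl, MeOH/THF (1:1), 50 °C, N2, degassed
Reagents that add atoms: none (H+ with solvent scavenging the oxocarbenium)
Why: Acid-catalysed acetal hydrolysis removes all three MOM groups, while aryl benzyl ethers and the flavone core are stable. The product is a baicalein-type triol, so air is excluded.

**Step 7**
Reactants: 8
Product: 9 (tributylammonium 5,6-dihydroxy-3',4'-bis(benzyloxy)flavon-7-yl sulfate)
Conditions: Bu3N·SO3 (1.1 equiv), MeCN, 50 °C, Ar, dark
Reagents that add atoms: tributylsulfoammonium betaine, CCCC[N+](CCCC)(CCCC)S(=O)(=O)[O-] (supplies SO3)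
Why: Proposed new method: the 7-OH is para to the carbonyl (vinylogous acid, pKa about 7) and is much more acidic than the 6-OH, while the 5-OH is H-bonded to C4=O. Amine-buffered sulfuryl transfer therefore sulfates the 7-phenolate selectively, by analogy with the known 7-O-selective alkylation of baicalein and with Bu3N·SO3 sulfation of phenols.

**Step 8**
Reactants: 9
Product: 10 (6-hydroxyluteolin 7-sulfate, target, isolated as the Na salt)
Conditions: H2 (1 atm), 10% Pd/C, MeOH/THF, rt, stopped at consumption of 9; then Dowex-Na+ and C18 purification
Reagents that add atoms: none (H2 only; Na+ enters as counter-ion on ion exchange)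
Why: Catalytic hydrogenolysis cleaves both benzyl ethers to the catechol. Aryl sulfate monoester anions are stable to H2/Pd, and the short reaction time protects the C2=C3 bond.

## Compound list
1 | 3,4,5-trihydroxybenzaldehyde | O=Cc1cc(O)c(O)c(O)c1 | starting material
2 | 3,4,5-tris(methoxymethoxy)benzaldehyde | O=Cc1cc(OCOC)c(OCOC)c(OCOC)c1 | intermediate
3 | 3,4,5-tris(methoxymethoxy)phenol | Oc1cc(OCOC)c(OCOC)c(OCOC)c1 | intermediate
4 | 2-iodo-3,4,5-tris(methoxymethoxy)phenol | Oc1cc(OCOC)c(OCOC)c(OCOC)c1I | intermediate
5 | 3,4-bis(benzyloxy)benzaldehyde | O=Cc1ccc(OCc2ccccc2)c(OCc2ccccc2)c1 | starting material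
6 | 1,2-bis(benzyloxy)-4-ethynylbenzene | C#Cc1ccc(OCc2ccccc2)c(OCc2ccccc2)c1 | intermediate
7 | 3',4'-bis(benzyloxy)-5,6,7-tris(methoxymethoxy)flavone | O=c1cc(-c2ccc(OCc3ccccc3)c(OCc3ccccc3)c2)oc2cc(OCOC)c(OCOC)c(OCOC)c12 | intermediate
8 | 3',4'-bis(benzyloxy)-5,6,7-trihydroxyflavone | O=c1cc(-c2ccc(OCc3ccccc3)c(OCc3ccccc3)c2)oc2cc(O)c(O)c(O)c12 | intermediate
9 | tributylammonium 3',4'-bis(benzyloxy)-5,6-dihydroxyflavon-7-yl sulfate | O=c1cc(-c2ccc(OCc3ccccc3)c(OCc3ccccc3)c2)oc2cc(OS(=O)(=O)[O-])c(O)c(O)c12.CCCC[NH+](CCCC)CCCC | intermediate
10 | 6-hydroxyluteolin 7-sulfate (achiral) | O=c1cc(-c2ccc(O)c(O)c2)oc2cc(OS(=O)(=O)O)c(O)c(O)c12 | target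

**Total steps:** 8 (including the one-pot two-operation Step 2).
**Longest linear sequence:** 7 steps (1 → 2 → 3 → 4 → 7 → 8 → 9 → 10, via Steps 1, 2, 3, 5, 6, 7, 8).

## Three steps most likely to fail
1. **Step 7, regioselective 7-sulfation.** The 6-OH may also be sulfated, and the electron-rich triol can oxidize to an o-quinone.
   Fallback: temporarily mask the 5,6-diol of 8 as its cyclic phenylboronate (PhB(OH)2), sulfate the lone 7-OH, then release the boronate with a diol or H2O2 workup before hydrogenolysis. Alternatively, hydrogenolyze 8 first and sulfate 6-hydroxyluteolin enzymatically with an aryl sulfotransferase and p-nitrophenyl sulfate.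
2. **Step 5, carbonylative annulation.** The electron-rich aryl iodide is hindered by the ortho-OMOM, so slow oxidative addition, direct Sonogashira giving a 2-arylbenzofuran, or aurone formation could compete.
   Fallback: abandon the one-pot Pd route and use the classical stepwise flavone construction. Acylate an A-ring phenol to the 2-hydroxyacetophenone, carry out Baker–Venkataraman with 3,4-bis(benzyloxy)benzoyl chloride, and close the ring with acid. The A-ring protecting groups would have to be changed because MOM does not survive Lewis-acid acylation.
3. **Step 8, hydrogenolysis.** The catalyst may be poisoned by the sulfate, the C2=C3 bond may be over-reduced to the flavanone, or sulfate may be lost.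
   Fallback: replace the B-ring benzyls with a non-reductively removable catechol protecting group. Use 3,4-bis(TBS-oxy)phenylacetylene in place of 6, then remove the silyl groups with fluoride after the acidic MOM removal, since aryl sulfate monoesters tolerate fluoride.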